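Write the balance of the enzyme, not of the substrate. Your flask, elm, is closed, stirred and isothermal, and it has been followed up to its last reading. You are asked about it at 80 min and about the remedies that could follow.

| setting | elm | cedar | flask |
|---|---|---|---|
| substrate | 0.050 M | 0.050 M | 0.050 M |
| free enzyme | 5 µM | 5 µM | 5.0 µM |
| temperature | 25 °C | 20 °C | 25 °C |
| remark | the very flask that is asked about, followed so far | run made earlier |  |
| time |  |  | 80 min |

| elm: time / min | elm: product / % | cedar: time / min | cedar: product / % |
|---|---|---|---|
| 3.00 | 6.2 | 3.00 | 5.6 |
| 10.0 | 12.3 | 10.0 | 13.2 |
| 20.0 | 14.2 | 20.0 | 17.7 |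
| 30.0 | 13.9 | 30.0 | 19.0 |
| 40.0 | 13.8 | 40.0 | 19.1 |
| 50.0 | 14.4 | 50.0 | 19.8 |
| 60.0 | 13.9 | 60.0 | 19.8 |

(readings scatter by 0.3 percentage points)

- winter: at 80 min raise the temperature by 10 K, then wait 40 min
- dusk: at 80 min take out 90 % of the product then present, then wait 40 min
- spring: change nothing and wait 40 min more
- autumn: at 80 min add free enzyme, 100 % of the amount charged, then wait 40 min

- removed product is counted in
- reactions considered so far: free enzyme -> unfolded enzyme; substrate + free enzyme <-> complex; complex -> free enzyme + product; substrate + free enzyme -> spent catalyst A; free enzyme -> spent catalyst B
- additions bring no volume worth counting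

* product, in percent of the substrate first charged, at 80 min
* the remedy with the largest gain of product, or "none" below 2 percentage points (winter / dusk / spring / autumn / none)
* product present, with what was taken out counted in, in percent of the substrate first charged, after winter
* product present, with what was taken out counted in, in percent of the substrate first charged, after autumn

In elm the product stays flat from 30.0 min on, near 14.0 %. Yet 86.0 % of the substrate is left, so the substrate has not run out. The substrate outnumbers the free enzyme 10000 to one, and the enzyme returns from each round. But the listed steps also take it out of the round, and none of them reverses the product step. So I treat the enzyme as the limiting reagent, though a plateau by itself does not separate a lost enzyme from an equilibrium.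

Fold the givens into one number, the plateau share times the [substrate] charged over the [free enzyme] charged. Call it the turnover capacity: the mean number of rounds one enzyme molecule makes before it leaves the round. In elm it reads 1400.

Is one number enough? Cedar reads 1980 at 20 °C, more than elm, so the number belongs to a temperature. It may also shift with [substrate], which in elm has fallen to 86.0 % of its charge.

My reckoning gives 14.0 % at 80 min. Waiting, heating and taking out product act on a lost enzyme, so I expect no gain from them. I count autumn's fresh charge as worth 14 percentage points, more than the margin, for 28.0 % in all.

The forecast gives 14.1 % at 80 min, autumn as the best remedy and 14.1 % after winter. Its 27.5 % after autumn is lower than my figure, since it expects the second batch to be perhaps slightly less at the lower substrate. Its ground: “I read the plateau as dead enzyme, not equilibrium”.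

The flask gives 14.1 %, 14.1 % after winter, 27.4 % after autumn, and autumn as the best remedy.

    free enzyme → unfolded enzyme (k = 0.00662 min⁻¹, Ea = 229 kJ mol⁻¹)
    substrate + free enzyme ⇌ complex (K = 9.70 M⁻¹, k = 10600 M⁻¹ s⁻¹, Ea = 15.0 kJ mol⁻¹, ΔH = −42.0 kJ mol⁻¹)
    complex → free enzyme + product (k = 856 min⁻¹, Ea = 57.0 kJ mol⁻¹)
    substrate + free enzyme → spent catalyst A (k = 3.71 M⁻¹ min⁻¹, Ea = 55.0 kJ mol⁻¹)
    free enzyme → spent catalyst B (k = 0.0907 min⁻¹, Ea = 83.0 kJ mol⁻¹)
    (constants at 25 °C)

Half of the turnover of complex to product is done by 3.60 min, far sooner than the 80 min at which you act. Free enzyme has a half-life of 7.6 min by the path to spent catalyst B alone, and at 80.0 min the share that can still turn over is 0 %. Autumn's real gain is 13 points, against 14 points from the capacity. For a neighbour of elm charged with 2.0 × 10⁻⁵ M of free enzyme, the capacity gives 56.0 %, and that flask stands at 51.0 %.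

The readings were generated by integration on assumed constants; the scatter is artificial.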